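**Strategy**

Ring B of the naphthalene (C1–C4, C4a, C8a; ring A carries the oxygens) is disconnected at C2, the methyl-bearing carbon flanked by aryl-bearing C1 and methyl-bearing C3. Removing C2 leaves a 3-aryl-2-methyl-1H-indene whose CH2 is the future C4–H. In one operation dibromocarbene adds to the indene C2=C3 bond and the fused dibromocyclopropane opens with loss of HBr: the C1–C2 and C2–C3 bonds form, the five-membered ring becomes aromatic ring B, and bromine remains on C2 as the handle for the second methyl group. The precursor is 6-benzyloxy-5-methoxy-2-methyl-3-(3,4,5-trimethoxyphenyl)-1H-indene, reached from a benzyl-protected indanone by α-methylation and aryl addition–dehydration.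

Key step: step 3

Remark: the target is numbered as a naphthalene with aryl on C1, methyls on C2 and C3, OH on C6 and OMe on C7; it is achiral and every chiral intermediate is racemic. 5-Benzyloxy-6-methoxy-1-indanone and 3,4,5-trimethoxyphenylmagnesium bromide (THF solution) are assumed to be purchasable as such. The indanone C5 oxygen (para to the ring carbon that carries C=O) maps onto the naphthalene C6 hydroxyl, and the benzyl ether masks it because a free phenoxide would react with dibromocarbene.

**Route**

Step 1
Reactants: 1 5-(benzyloxy)-6-methoxy-2,3-dihydro-1H-inden-1-one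
Product: 3 5-(benzyloxy)-6-methoxy-2-methyl-2,3-dihydro-1H-inden-1-one (racemic), via lithium enolate 2 (not isolated)
Conditions: LiN(iPr)2 (1.05 equiv), THF, −78 °C; then MeI (1.2 equiv), −78 → −20 °C
Reagents that add atoms: iodomethane, CI; lithium diisopropylamide, [Li]N(C(C)C)C(C)C (lithium in intermediate 2 only)
Why: Kinetic deprotonation can only occur at C2, and SN2 C-alkylation of the lithium enolate with iodomethane at low temperature should favour monomethylation (enolate alkylation); the new C2 stereocentre forms as a racemate and is erased in step 2.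

Step 2
Reactants: 3 5-(benzyloxy)-6-methoxy-2-methyl-2,3-dihydro-1H-inden-1-one; 4 3,4,5-trimethoxyphenylmagnesium bromide (0.5 M in THF)
Product: 6 6-(benzyloxy)-5-methoxy-2-methyl-3-(3,4,5-trimethoxyphenyl)-1H-indene, via tertiary indanol 5 (not isolated)
Conditions: 4 (1.5 equiv), LaCl3·2LiCl (1.0 equiv), THF, 0 °C → rt; then 4 M HCl, rt
Reagents that add atoms: 3,4,5-trimethoxyphenylmagnesium bromide (compound 4), COc1cc([Mg]Br)cc(OC)c1OC
Why: Lewis-acid-assisted Grignard 1,2-addition to the α-branched ketone should outrun enolisation, and the doubly benzylic tertiary alcohol 5 then loses water by acid-catalysed E1 elimination, which can only give the tetrasubstituted alkene between the aryl-bearing carbon and C2 because C2–H is the sole β-hydrogen; both stereocentres of 5 disappear.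

Step 3
Reactants: 6 6-(benzyloxy)-5-methoxy-2-methyl-3-(3,4,5-trimethoxyphenyl)-1H-indene; 7 bromoform
Product: 9 6-(benzyloxy)-2-bromo-7-methoxy-3-methyl-1-(3,4,5-trimethoxyphenyl)naphthalene, via fused dibromocyclopropane 8 (not isolated)
Conditions: CHBr3 (2 equiv), KOtBu (4.5 equiv), toluene, −20 °C → rt; then 60 °C
Reagents that add atoms: bromoform (compound 7), BrC(Br)Br
Why: tert-Butoxide turns bromoform into singlet dibromocarbene by α-elimination, and the carbene adds in a concerted cheletropic [2+1] step to the electron-rich, tetrasubstituted styrenic C2=C3 bond of 6 to give the cis-fused dibromocyclopropane 8. In 8 the bromide that lies over the five-membered ring ionises while the bond shared by the two rings breaks in a two-electron disrotatory electrocyclic opening (Woodward–Hoffmann rules), giving a six-membered 2-bromoallyl cation stabilised by ring A, by the para benzyloxy group and by the trimethoxyphenyl ring; tert-butoxide then removes a proton from the former indene CH2 (now C4) and ring B is aromatic. The closest known reaction type is the dihalocarbene ring expansion of indenes to 2-halonaphthalenes, the carbocyclic counterpart of the Ciamician–Dennstedt reaction. Ring B is not closed by an endo or exo cyclisation but by ring enlargement: the carbene carbon is already bonded to C1 and C3 in the three-membered ring and becomes C2 of the six-membered ring when the old C–C bond opens. No stereocentre has to be controlled, since the two in 8 are cis by necessity and vanish on aromatisation. The step needs chemoselectivity for the alkene over the arenes and the benzylic ether C–H bonds, which the high nucleophilicity of the alkoxy-conjugated alkene should secure, and a defined position for bromine, which follows from the 3-aryl-2-methyl tautomer being the favoured indene; bromide formed from the minor 1-aryl tautomer would still converge on 11 after step 4, because C2 and C3 both end up methylated.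

Step 4
Reactants: 9 6-(benzyloxy)-2-bromo-7-methoxy-3-methyl-1-(3,4,5-trimethoxyphenyl)naphthalene
Product: 11 6-(benzyloxy)-7-methoxy-2,3-dimethyl-1-(3,4,5-trimethoxyphenyl)naphthalene, via 2-naphthyllithium 10 (not isolated)
Conditions: n-BuLi (1.2 equiv), THF, −78 °C; then MeI (3 equiv), −78 °C → rt
Reagents that add atoms: iodomethane, CI; n-butyllithium, [Li]CCCC (lithium in intermediate 10 only)
Why: Bromine–lithium exchange at −78 °C is much faster than deprotonation of the benzylic or methoxy C–H bonds, and the aryllithium 10 is then methylated by iodomethane in an SN2 reaction, which places the second methyl on C2.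

Step 5
Reactants: 11 6-(benzyloxy)-7-methoxy-2,3-dimethyl-1-(3,4,5-trimethoxyphenyl)naphthalene
Product: 12 3-methoxy-6,7-dimethyl-5-(3,4,5-trimethoxyphenyl)naphthalen-2-ol (target)
Conditions: H2 (1 atm), 10% Pd/C, EtOAc–MeOH, rt
Reagents that add atoms: none
Why: Palladium-catalysed hydrogenolysis cleaves the benzylic C–O bond of the aryl benzyl ether at room temperature and 1 atm, conditions under which the naphthalene core and the methyl ethers should be untouched.

**Compound list**

1 | 5-(benzyloxy)-6-methoxy-2,3-dihydro-1H-inden-1-one | COc1cc2c(cc1OCc1ccccc1)CCC2=O | starting material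
2 | lithium 6-(benzyloxy)-5-methoxy-1H-inden-3-olate (lithium enolate of 1) | COc1cc2c(cc1OCc1ccccc1)CC=C2[O-].[Li+] | intermediate
3 | 5-(benzyloxy)-6-methoxy-2-methyl-2,3-dihydro-1H-inden-1-one (racemic) | COc1cc2c(cc1OCc1ccccc1)CC(C)C2=O | intermediate
4 | 3,4,5-trimethoxyphenylmagnesium bromide | COc1cc([Mg]Br)cc(OC)c1OC | starting material
5 | 5-(benzyloxy)-6-methoxy-2-methyl-1-(3,4,5-trimethoxyphenyl)-2,3-dihydro-1H-inden-1-ol (racemic, mixture of diastereomers) | COc1cc2c(cc1OCc1ccccc1)CC(C)C2(O)c1cc(OC)c(OC)c(OC)c1 | intermediate
6 | 6-(benzyloxy)-5-methoxy-2-methyl-3-(3,4,5-trimethoxyphenyl)-1H-indene | COc1cc2c(cc1OCc1ccccc1)CC(C)=C2c1cc(OC)c(OC)c(OC)c1 | intermediate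
7 | bromoform | BrC(Br)Br | starting material
8 | 4-(benzyloxy)-1,1-dibromo-3-methoxy-6a-methyl-1a-(3,4,5-trimethoxyphenyl)-1,1a,6,6a-tetrahydrocyclopropa[a]indene (racemic; ring fusion necessarily cis; the CBr2 bridge spans the former indene C2 and C3) | COc1cc2c(cc1OCc1ccccc1)CC1(C)C(Br)(Br)C21c1cc(OC)c(OC)c(OC)c1 | intermediate
9 | 6-(benzyloxy)-2-bromo-7-methoxy-3-methyl-1-(3,4,5-trimethoxyphenyl)naphthalene | COc1cc2c(-c3cc(OC)c(OC)c(OC)c3)c(Br)c(C)cc2cc1OCc1ccccc1 | intermediate
10 | [6-(benzyloxy)-7-methoxy-3-methyl-1-(3,4,5-trimethoxyphenyl)naphthalen-2-yl]lithium | COc1cc2c(-c3cc(OC)c(OC)c(OC)c3)c([Li])c(C)cc2cc1OCc1ccccc1 | intermediate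
11 | 6-(benzyloxy)-7-methoxy-2,3-dimethyl-1-(3,4,5-trimethoxyphenyl)naphthalene | COc1cc2c(-c3cc(OC)c(OC)c(OC)c3)c(C)c(C)cc2cc1OCc1ccccc1 | intermediate
12 | 3-methoxy-6,7-dimethyl-5-(3,4,5-trimethoxyphenyl)naphthalen-2-ol (achiral) | COc1cc2c(-c3cc(OC)c(OC)c(OC)c3)c(C)c(C)cc2cc1O | target

**Step count and risks**

Total step count: 5. Longest linear sequence: 5 steps (1 → 12).

Steps most likely to fail, riskiest first:

1. Step 3 (carbene ring expansion). tert-Butoxide may deprotonate the indene CH2 in competition with carbene transfer, so that the double bond migrates and the indenyl anion consumes carbene. Addition to the crowded tetrasubstituted alkene may also be slow enough for excess carbene to insert into the benzylic C–H bonds of the ether. The fallback sets out from 6 and avoids alkoxide base altogether. Heating 6 with Cl3CCO2Na in 1,2-dimethoxyethane at reflux releases dichlorocarbene by decarboxylation and should give 4-(benzyloxy)-1,1-dichloro-3-methoxy-6a-methyl-1a-(3,4,5-trimethoxyphenyl)-1,1a,6,6a-tetrahydrocyclopropa[a]indene F1. On continued heating this should open with loss of HCl to 6-(benzyloxy)-2-chloro-7-methoxy-3-methyl-1-(3,4,5-trimethoxyphenyl)naphthalene F2. Suzuki–Miyaura methylation of the chloride (MeB(OH)2, Pd(OAc)2, SPhos, K3PO4, toluene–water, 100 °C) then returns to the route at 11, so step 4 is bypassed as well.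

2. Step 2 (aryl addition and dehydration). The basic aryl nucleophile may enolise the α-branched ketone instead of adding, so that ketone is returned on quench; the electron-rich indene may also oligomerise during the acid treatment. The fallback sets out from 3 and replaces carbonyl addition by cross-coupling. Enolisation with LiN(SiMe3)2 in THF at −78 °C and trapping with PhNTf2 should give 6-(benzyloxy)-5-methoxy-2-methyl-1H-inden-3-yl trifluoromethanesulfonate F3. Suzuki–Miyaura coupling with commercial 3,4,5-trimethoxyphenylboronic acid (Pd(PPh3)4, K2CO3, dioxane–water, 80 °C) returns to the route at 6 with no acid step.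

3. Step 1 (α-methylation). Proton exchange between the methylated ketone and unreacted enolate may lead to double methylation alongside recovered 1. The fallback sets out from 1 and uses an activating ester so that only one alkylation is possible. Acylation with dimethyl carbonate and NaH in refluxing THF should give methyl 5-(benzyloxy)-6-methoxy-1-oxo-2,3-dihydro-1H-indene-2-carboxylate F4. Methylation of its single acidic position (K2CO3, MeI, acetone) gives methyl 5-(benzyloxy)-6-methoxy-2-methyl-1-oxo-2,3-dihydro-1H-indene-2-carboxylate F5. Krapcho dealkoxycarbonylation (LiCl, wet DMSO, 140 °C) returns to the route at 3.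

**Further compounds**

F1 | step 3 | 4-(benzyloxy)-1,1-dichloro-3-methoxy-6a-methyl-1a-(3,4,5-trimethoxyphenyl)-1,1a,6,6a-tetrahydrocyclopropa[a]indene (racemic, cis-fused) | COc1cc2c(cc1OCc1ccccc1)CC1(C)C(Cl)(Cl)C21c1cc(OC)c(OC)c(OC)c1
F2 | step 3 | 6-(benzyloxy)-2-chloro-7-methoxy-3-methyl-1-(3,4,5-trimethoxyphenyl)naphthalene | COc1cc2c(-c3cc(OC)c(OC)c(OC)c3)c(Cl)c(C)cc2cc1OCc1ccccc1
F3 | step 2 | 6-(benzyloxy)-5-methoxy-2-methyl-1H-inden-3-yl trifluoromethanesulfonate | COc1cc2c(cc1OCc1ccccc1)CC(C)=C2OS(=O)(=O)C(F)(F)F
F4 | step 1 | methyl 5-(benzyloxy)-6-methoxy-1-oxo-2,3-dihydro-1H-indene-2-carboxylate (racemic) | COc1cc2c(cc1OCc1ccccc1)CC(C(=O)OC)C2=O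
F5 | step 1 | methyl 5-(benzyloxy)-6-methoxy-2-methyl-1-oxo-2,3-dihydro-1H-indene-2-carboxylate (racemic) | COc1cc2c(cc1OCc1ccccc1)CC(C)(C(=O)OC)C2=O
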